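**Retrosynthetic overview**

1. Presumed biogenesis: Claisen/Diels–Alder caging of a prenylated xanthone, oxidative C9–C9a scission to a quinone acid, then carboxylate oxa-Michael closure to the spiro ketal-lactone. The route uses the same ring-forming events but reaches the quinone-acid level directly, so the C9–C9a bond is never made.
2. Last disconnection (cage): target ⇒ an aromatic spiro ketal-lactone phenol carrying two 1,1-dimethylallyl ethers. A boron-templated enantioselective Claisen/Diels–Alder cascade builds the bicyclo[2.2.2]octene and tetrahydrofuran rings and all four cage stereocentres in the final step.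
3. Spiro 1,3-dioxin-4-one ⇒ salicylic acid fragment + 2-hydroxy-1,4-quinone fragment (ester formation, then oxa-Michael at the same quinone carbon).
4. Acid fragment ⇒ methyl 2,3,4-trihydroxybenzoate (reverse prenylation, para-oxidation). Quinone fragment ⇒ phloroglucinol + prenal (oxa-6π chromene closure), oxidation, C-prenylation.
5. Ring order: chromene → spiro dioxinone → cage (carbocycle and tetrahydrofuran together).

Numbering note: for the benzoate ring, xanthone-type locants are used: C10a (ring-oxygen carbon), C5 and C6 (allyloxy carbons), C7 (OH), C8 (H), C8a (carboxyl-bearing carbon). C4a is the spiro carbon and C4 the prenyl-bearing CH of ring A.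

Assumption 1: the natural configuration at the two epimerisable centres (spiro C4a and C4) is the thermodynamically preferred one relative to the cage, as expected if the last biosynthetic oxa-Michael closure is reversible.

Assumption 2: the (S,S)-bromoborane gives the cage enantiomer shown; if the sense of induction is opposite, the equally available (R,R)-reagent is used.

**Route**

Step 1
Reactants: 1 2-methylbut-3-en-2-ol
Product: 2 tert-butyl 2-methylbut-3-en-2-yl carbonate
Conditions: n-BuLi (1.05 equiv), THF, 0 °C; di-tert-butyl dicarbonate (1.1 equiv), 0 °C → rt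
Reagents that add atoms: di-tert-butyl dicarbonate, CC(C)(C)OC(=O)OC(=O)OC(C)(C)C
Why: O-acylation of the lithium alkoxide by the dicarbonate gives the mixed carbonate (standard carbonate formation); no stereocentre.

Step 2
Reactants: 3 methyl 2,3,4-trihydroxybenzoate; 2 tert-butyl 2-methylbut-3-en-2-yl carbonate (2.3 equiv)
Product: 4 methyl 2-hydroxy-3,4-bis[(2-methylbut-3-en-2-yl)oxy]benzoate
Conditions: Pd(PPh3)4 (5 mol%), THF, 0 °C → rt
Reagents that add atoms: none
Why: Tsuji–Trost O-allylation: zerovalent palladium ionises 2 (loss of CO2 and tert-butoxide) to a 1,1-dimethyl-π-allyl complex that the two free phenoxides attack at the tertiary terminus (kinetic, branched ethers), while the ester-chelated 2-OH is not alkylated; no stereocentre.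

Step 3
Reactants: 4 methyl 2-hydroxy-3,4-bis[(2-methylbut-3-en-2-yl)oxy]benzoate
Product: 6 methyl 2,5-dihydroxy-3,4-bis[(2-methylbut-3-en-2-yl)oxy]benzoate, via quinone ester 5 (not isolated)
Conditions: potassium nitrosodisulfonate K2[ON(SO3)2] (2.5 equiv), KH2PO4 buffer, H2O/acetone, 0 °C → rt; then aq. Na2S2O4, EtOAc, 0 °C
Reagents that add atoms: potassium nitrosodisulfonate, [K+].[K+].[O-]S(=O)(=O)N([O])S(=O)(=O)[O-]
Why: Teuber oxidation: the nitrosodisulfonate radical abstracts the phenolic H and a second equivalent oxygenates the only free para carbon (the future C7) to give the para-quinone, which dithionite reduces at once to the hydroquinone so that the sensitive tert-allyl vinylogous esters of 5 are not kept; no stereocentre.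

Step 4
Reactants: 6 methyl 2,5-dihydroxy-3,4-bis[(2-methylbut-3-en-2-yl)oxy]benzoate
Product: 7 methyl 2-hydroxy-3,4-bis[(2-methylbut-3-en-2-yl)oxy]-5-[(triisopropylsilyl)oxy]benzoate
Conditions: triisopropylsilyl chloride (1.1 equiv), imidazole, DMF, 0 °C → rt
Reagents that add atoms: triisopropylsilyl chloride, CC(C)[Si](Cl)(C(C)C)C(C)C
Why: Silyl ether formation under steric and hydrogen-bond control: the bulky silyl chloride reacts only with the unhindered 5-OH, the 2-OH being chelated to the ester and flanked by two substituents.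

Step 5
Reactants: 7 methyl 2-hydroxy-3,4-bis[(2-methylbut-3-en-2-yl)oxy]-5-[(triisopropylsilyl)oxy]benzoate
Product: 8 2-hydroxy-3,4-bis[(2-methylbut-3-en-2-yl)oxy]-5-[(triisopropylsilyl)oxy]benzoic acid
Conditions: LiOH·H2O (4 equiv), degassed THF/MeOH/H2O, 40 °C; then 1 M HCl to pH 3, 0 °C, immediate extraction
Reagents that add atoms: lithium hydroxide, [Li+].[OH-]
Why: Saponification (acyl substitution); the aryl triisopropylsilyl ether and the tertiary allyl aryl ethers tolerate LiOH, and the cold, brief acidification spares the acid-labile ethers.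

Step 6
Reactants: 9 phloroglucinol (2 equiv); 10 3-methylbut-2-enal
Product: 12 2,2-dimethyl-2H-chromene-5,7-diol, via ortho-quinone methide 11 (not isolated)
Conditions: ethylenediammonium diacetate (10 mol%), MeOH/THF, 60 °C
Reagents that add atoms: none
Why: Amine-catalysed Knoevenagel condensation (loss of water) gives ortho-quinone methide 11, which closes by oxa-6π electrocyclisation (formal 3+3 chromene annulation, the biomimetic pyran closure); the symmetric triol allows one regioisomer only and its excess suppresses double annulation.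

Step 7
Reactants: 12 2,2-dimethyl-2H-chromene-5,7-diol
Product: 13 7-hydroxy-2,2-dimethyl-2H-chromene-5,8-dione
Conditions: potassium nitrosodisulfonate K2[ON(SO3)2] (2.2 equiv), KH2PO4 buffer (pH 6), H2O/MeOH, 0 °C → rt; mild acidification, extraction
Reagents that add atoms: potassium nitrosodisulfonate, [K+].[K+].[O-]S(=O)(=O)N([O])S(=O)(=O)[O-]
Why: Teuber oxidation of a resorcinol: oxygen enters at C8, para to the 5-OH and ortho to the 7-OH (not between the two hydroxyls), giving the 2-hydroxy-1,4-quinone directly; no stereocentre.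

Step 8
Reactants: 13 7-hydroxy-2,2-dimethyl-2H-chromene-5,8-dione; 2 tert-butyl 2-methylbut-3-en-2-yl carbonate (1.0 equiv)
Product: 14 7-hydroxy-2,2-dimethyl-6-(3-methylbut-2-en-1-yl)-2H-chromene-5,8-dione
Conditions: Pd(PPh3)4 (5 mol%), THF, rt → 40 °C
Reagents that add atoms: none
Why: Tsuji–Trost C-allylation: the vinylogous-acid anion of 13 is a soft carbon nucleophile that attacks the π-prenyl palladium complex at its unsubstituted terminus, placing a linear prenyl group on C6 (the only enolisable carbon), while any O-allyl vinylogous ester is re-ionised by the catalyst; no stereocentre.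

Step 9
Reactants: 8 2-hydroxy-3,4-bis[(2-methylbut-3-en-2-yl)oxy]-5-[(triisopropylsilyl)oxy]benzoic acid; 14 7-hydroxy-2,2-dimethyl-6-(3-methylbut-2-en-1-yl)-2H-chromene-5,8-dione
Product: 16 2',2'-dimethyl-6'-(3-methylbut-2-en-1-yl)-7,8-bis[(2-methylbut-3-en-2-yl)oxy]-6-[(triisopropylsilyl)oxy]spiro[1,3-benzodioxine-2,7'-chromene]-4,5',8'(6'H)-trione (racemic; spiro C and adjacent CH epimerisable), via acyloxyquinone ester 15 (not isolated)
Conditions: N,N'-diisopropylcarbodiimide (1.3 equiv), DMAP (0.2 equiv), CH2Cl2, 0 °C → rt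
Reagents that add atoms: none
Why: Proposed new method: carbodiimide/DMAP acylation of the acidic quinone enol by the salicylic acid gives acyloxyquinone 15, in which the neighbouring phenol adds in 6-membered oxa-Michael fashion to the acyloxy-bearing quinone carbon (β to the C5 carbonyl) with C-protonation at the prenylated carbon, so the dehydrating agent achieves a net ketalisation of the hydroxyquinone by the salicylic acid (the biogenetic carboxylate-to-quinone ring closure); the closest known reactions are Steglich O-acylation of 2-hydroxy-1,4-quinones and base-mediated double O-addition of salicylic acids to ynones giving 1,3-benzodioxin-4-ones; the two new stereocentres are labile (reversible oxa-Michael, enolisation) and are left uncontrolled here.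

Step 10
Reactants: 16 the silyl-protected spiro ketal-lactone
Product: 17 6-hydroxy-2',2'-dimethyl-6'-(3-methylbut-2-en-1-yl)-7,8-bis[(2-methylbut-3-en-2-yl)oxy]spiro[1,3-benzodioxine-2,7'-chromene]-4,5',8'(6'H)-trione (racemic; spiro C and adjacent CH epimerisable)
Conditions: Bu4NF (1.1 equiv), AcOH (1.2 equiv), THF, 0 °C
Reagents that add atoms: none
Why: Fluoride cleavage of the aryl silyl ether; acetic acid buffering keeps the phenoxide from opening the base-sensitive ketal-lactone.

Step 11
Reactants: 17 the spiro ketal-lactone phenol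
Product: 21 target CNP0222516.1 (caged spiro ketal-lactone), via aryloxyborane 18 (not isolated), via Claisen dienone borinate 19 (not isolated), via caged borinate 20 (not isolated)
Conditions: (S,S)-TsNHCH(Ph)CH(Ph)NHTs, BBr3, CH2Cl2, 0 °C → rt, evacuate (gives the bromoborane, 1.05 equiv); 17, Et3N (1.2 equiv), CH2Cl2, −78 °C → −20 °C → 35 °C; Et3N (1 equiv), rt; MeOH, aq. NaHCO3
Reagents that add atoms: none
Why: Proposed new method: the bromoborane forms aryloxyborane 18, whose boron chelates the neighbouring O6 ether, so the 1,1-dimethylallyl group shifts (3,3-sigmatropic, charge-accelerated aromatic Claisen) from O6 to C5 at low temperature over the arene face left open by the sulfonyl groups, fixing C5 as R in dienone 19; the vinyl group of the remaining allyl ether then adds across C10a/C7 from the only face its tether can reach (intramolecular Diels–Alder), which sets the other three cage centres, and the amine equilibrates spiro C4a and C4 through retro-oxa-Michael/oxa-Michael and enolisation to the stable epimer; the closest known reactions are the enantioselective aromatic Claisen rearrangement of catechol monoallyl ethers mediated by this chiral bromoborane and the thermal Claisen/Diels–Alder cascade of 5,6-bis(1,1-dimethylallyloxy)xanthones to caged xanthones.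

**Compound list**

1 | 2-methylbut-3-en-2-ol | CC(C)(O)C=C | starting material
2 | tert-butyl 2-methylbut-3-en-2-yl carbonate | CC(C)(C=C)OC(=O)OC(C)(C)C | intermediate
3 | methyl 2,3,4-trihydroxybenzoate | COC(=O)c1ccc(O)c(O)c1O | starting material
4 | methyl 2-hydroxy-3,4-bis[(2-methylbut-3-en-2-yl)oxy]benzoate | COC(=O)c1ccc(OC(C)(C)C=C)c(OC(C)(C)C=C)c1O | intermediate
5 | methyl 4,5-bis[(2-methylbut-3-en-2-yl)oxy]-3,6-dioxocyclohexa-1,4-diene-1-carboxylate (quinone ester, not isolated) | COC(=O)C1=CC(=O)C(OC(C)(C)C=C)=C(OC(C)(C)C=C)C1=O | intermediate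
6 | methyl 2,5-dihydroxy-3,4-bis[(2-methylbut-3-en-2-yl)oxy]benzoate | COC(=O)c1cc(O)c(OC(C)(C)C=C)c(OC(C)(C)C=C)c1O | intermediate
7 | methyl 2-hydroxy-3,4-bis[(2-methylbut-3-en-2-yl)oxy]-5-[(triisopropylsilyl)oxy]benzoate | COC(=O)c1cc(O[Si](C(C)C)(C(C)C)C(C)C)c(OC(C)(C)C=C)c(OC(C)(C)C=C)c1O | intermediate
8 | 2-hydroxy-3,4-bis[(2-methylbut-3-en-2-yl)oxy]-5-[(triisopropylsilyl)oxy]benzoic acid | OC(=O)c1cc(O[Si](C(C)C)(C(C)C)C(C)C)c(OC(C)(C)C=C)c(OC(C)(C)C=C)c1O | intermediate
9 | phloroglucinol (benzene-1,3,5-triol) | Oc1cc(O)cc(O)c1 | starting material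
10 | 3-methylbut-2-enal (prenal) | CC(C)=CC=O | starting material
11 | 3,5-dihydroxy-6-(3-methylbut-2-en-1-ylidene)cyclohexa-2,4-dien-1-one (ortho-quinone methide, not isolated) | CC(C)=CC=C1C(=O)C=C(O)C=C1O | intermediate
12 | 2,2-dimethyl-2H-chromene-5,7-diol | CC1(C)C=Cc2c(O)cc(O)cc2O1 | intermediate
13 | 7-hydroxy-2,2-dimethyl-2H-chromene-5,8-dione | CC1(C)C=CC2=C(O1)C(=O)C(O)=CC2=O | intermediate
14 | 7-hydroxy-2,2-dimethyl-6-(3-methylbut-2-en-1-yl)-2H-chromene-5,8-dione | CC(C)=CCC1=C(O)C(=O)C2=C(C=CC(C)(C)O2)C1=O | intermediate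
15 | 2,2-dimethyl-6-(3-methylbut-2-en-1-yl)-5,8-dioxo-2H-chromen-7-yl ester of acid 8 (acyloxyquinone, not isolated) | CC(C)=CCC1=C(OC(=O)c3cc(O[Si](C(C)C)(C(C)C)C(C)C)c(OC(C)(C)C=C)c(OC(C)(C)C=C)c3O)C(=O)C2=C(C=CC(C)(C)O2)C1=O | intermediate
16 | silyl-protected spiro ketal-lactone: 4H-1,3-benzodioxin-4-one (6-OSi(iPr)3, 7,8-bis(2-methylbut-3-en-2-yloxy)) spiro-fused at C2 to C7 of 2,2-dimethyl-6-prenyl-6H-chromene-5,8-dione; racemic, no fixed stereocentre (spiro C and adjacent CH epimerisable) | CC(C)=CCC1C(=O)C2=C(OC(C)(C)C=C2)C(=O)C13OC(=O)c4cc(O[Si](C(C)C)(C(C)C)C(C)C)c(OC(C)(C)C=C)c(OC(C)(C)C=C)c4O3 | intermediate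
17 | spiro ketal-lactone phenol (6-OH analogue of 16); racemic, no fixed stereocentre | CC(C)=CCC1C(=O)C2=C(OC(C)(C)C=C2)C(=O)C13OC(=O)c4cc(O)c(OC(C)(C)C=C)c(OC(C)(C)C=C)c4O3 | intermediate
18 | aryloxyborane of 17 with the (4S,5S)-1,3-ditosyl-4,5-diphenyl-1,3,2-diazaborolidin-2-yl group on O7 (not isolated) | CC(C)=CCC1C(=O)C2=C(OC(C)(C)C=C2)C(=O)C13OC(=O)c4cc(OB5N(S(=O)(=O)c6ccc(C)cc6)[C@@H](c6ccccc6)[C@H](c6ccccc6)N5S(=O)(=O)c5ccc(C)cc5)c(OC(C)(C)C=C)c(OC(C)(C)C=C)c4O3 | intermediate
19 | Claisen dienone borinate: C5 (R) carries prenyl and the 2-methylbut-3-en-2-yloxy group, C6 ketone, C7 O-boryl enol, diene C7=C8–C8a=C10a (not isolated) | CC(C)=CCC1C(=O)C2=C(OC(C)(C)C=C2)C(=O)C13OC(=O)C4=C(O3)[C@@](CC=C(C)C)(OC(C)(C)C=C)C(=O)C(OB5N(S(=O)(=O)c6ccc(C)cc6)[C@@H](c6ccccc6)[C@H](c6ccccc6)N5S(=O)(=O)c5ccc(C)cc5)=C4 | intermediate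
20 | caged borinate: target skeleton with the bridgehead O7 still on boron; cage centres fixed (C5 R, C7 R, ring-fusion CH S, C10a S), spiro C4a and C4 equilibrating (not isolated) | CC(C)=CCC1C(=O)C2=C(OC(C)(C)C=C2)C(=O)C12OC(=O)C1=C[C@]3(OB5N(S(=O)(=O)c6ccc(C)cc6)[C@@H](c6ccccc6)[C@H](c6ccccc6)N5S(=O)(=O)c5ccc(C)cc5)C[C@H]4C(C)(C)O[C@@](CC=C(C)C)(C3=O)[C@@]14O2 | intermediate
21 | target CNP0222516.1: 4-oxatricyclo[4.3.1.0(3,7)]dec-8-en-2-one cage (bridgehead OH at C7, prenyl at C5) joined through a 1,3-dioxin-4-one to the spiro carbon of the 2,2-dimethyl-6-prenyl-chromene-5,8-dione unit; C4 S, spiro C4a S, C5 R, C7 R, ring-fusion CH S, C10a S | CC(C)=CC[C@H]1C(=O)C2=C(OC(C)(C)C=C2)C(=O)[C@@]12OC(=O)C1=C[C@]3(O)C[C@H]4C(C)(C)O[C@@](CC=C(C)C)(C3=O)[C@@]14O2 | target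

**Totals and fallbacks**

Total step count: 11. Longest linear sequence: 8 steps (steps 1, 2, 3, 4, 5, 9, 10, 11).

Most likely to fail, step 11 (boron-templated asymmetric cascade). The tertiary allyl ether may ionise under the Lewis acid and lose isoprene, or the facial bias may be low. The fallback sets out from 17 and uses no boron reagent. Heating 17 in DMF at 110 °C runs the purely thermal Claisen/Diels–Alder cascade, which is well established for aryl bis(1,1-dimethylallyl) ethers with a para carbonyl group. A catalytic amount of Et3N at rt then equilibrates the spiro and C4 centres. This gives the racemate, that is 21 together with its mirror image ent-21 F1. The two are separated by preparative chromatography on a chiral stationary phase (amylose tris(3,5-dimethylphenylcarbamate), hexane/2-propanol), and the route is rejoined at 21.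

Second, step 9 (carbodiimide spiroketalisation). N-Acylurea formation or intermolecular acyl transfer may compete. The fallback sets out from 14 and reverses the order of bond formation. Oxalyl chloride with catalytic DMF (CH2Cl2, 0 °C) converts the vinylogous acid into the vinylogous acid chloride 7-chloro-2,2-dimethyl-6-(3-methylbut-2-en-1-yl)-2H-chromene-5,8-dione F2. Acid 8 and Cs2CO3 in DMF (0 °C → rt) then give phenoxide addition–elimination at the chlorinated quinone carbon, followed by carboxylate oxa-Michael closure onto the same carbon. The route is rejoined at 16.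

Third, step 3 (para-oxidation of the ester-chelated phenol). The hydrogen-bonded, ester-deactivated phenol 4 may resist the nitrosodisulfonate radical. The fallback sets out from 2 and a different arene, commercial methyl 3,4,5-trihydroxybenzoate (methyl gallate) F3. Reaction with 2 (2.1 equiv) and Pd(PPh3)4 alkylates the most acidic 4-OH and one of the two equivalent flanking hydroxyls, giving methyl 3-hydroxy-4,5-bis[(2-methylbut-3-en-2-yl)oxy]benzoate F4. This phenol is not chelated, and its free para position is the future C10a. Oxidation with K2[ON(SO3)2] gives the same quinone ester, so the route is rejoined at 5, followed by the Na2S2O4 reduction of step 3.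

**Further compounds**

F1 | step 11 | ent-21, mirror image of the target | CC(C)=CC[C@@H]1C(=O)C2=C(OC(C)(C)C=C2)C(=O)[C@]12OC(=O)C1=C[C@@]3(O)C[C@@H]4C(C)(C)O[C@](CC=C(C)C)(C3=O)[C@]14O2
F2 | step 9 | 7-chloro-2,2-dimethyl-6-(3-methylbut-2-en-1-yl)-2H-chromene-5,8-dione | CC(C)=CCC1=C(Cl)C(=O)C2=C(C=CC(C)(C)O2)C1=O
F3 | step 3 | methyl 3,4,5-trihydroxybenzoate (methyl gallate) | COC(=O)c1cc(O)c(O)c(O)c1
F4 | step 3 | methyl 3-hydroxy-4,5-bis[(2-methylbut-3-en-2-yl)oxy]benzoate | COC(=O)c1cc(O)c(OC(C)(C)C=C)c(OC(C)(C)C=C)c1
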